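Assumption: C8 of the target carries two constitutionally identical CH2OC(O)CH(CH3)2 groups and the SMILES holds no stereodescriptor. The compound is therefore achiral, "the single enantiomer given" is read as this one achiral compound, and no step has to set or protect a configuration.

## The problem

Thymol (p-menthane) numbering is used: benzene ring C1–C6 with the methyl C7 on C1, OMe on C3 and the side-chain carbon C8 on C4; C9 and C10 are the two CH2 groups on C8. No ring has to be closed. The difficulty sits at C8, a fully substituted benzylic carbinol carbon bonded to ring carbon C4, to a free OH and to two O–CH2 carbons that each carry an isobutyrate. O–C8–C9–O and O–C8–C10–O are two 1,2-dioxygenated (dissonant) pairs that share C8, so neither C8–C9 nor C8–C10 can be made from an acyl carbon and an oxygenated CH2 carbon in their natural, both electrophilic, polarity. C8 is not a stereocentre, because its arms are identical and the molecule has a mirror plane; there is nothing to control or scramble, and a good plan should exploit this symmetry. The ring pattern (C8 ortho to OMe, para to C7) is not what electrophilic substitution of 3-methylanisole gives (attack para to OMe, at C6), so it is best bought. The three oxygens on C8–C10 must end up differentiated, with the two primary ones acylated and the tertiary one free. The groups are fragile both ways: C8–OH ionises in acid (tertiary, benzylic, ortho OMe, para methyl), the C8 alkoxide lies 1,2 to two esters and can take over an acyl group or expel a carboxylate, and the isobutyrates are electrophiles with an acidic α-H. The feature that makes the key step possible is the pattern at C8: one oxygen, the ring carbon C4 and two identical carbon arms, which is the signature of a twofold addition of one nucleophile to the carboxyl carbon of a 2-methoxy-4-methylbenzoyl unit. In addition, each arm holds an ester C=O that can clamp a metal on C9/C10 in a five-membered chelate, and the C3–OMe offers a second chelating site at the ketone stage.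

## Retrosynthesis

**C8–C9 and C8–C10, cut together.** Because the arms are identical, both bonds can be given to one reagent used twice. Target 8, through its chloromagnesium alkoxide 7, goes back to the aroyl chloride 2 and two equivalents of the acyloxymethylmagnesium carbenoid 5, with the α-acyloxy ketone 6 as the unisolated halfway point.
- The neighbouring cut C4–C8 leaves the dissonant O–C–C–O pattern untouched. That pattern must then be bought in a C3 ketone and either protected or exposed to a hard aryl-metal.
- The C–O cuts build two identical arms in separate operations.
- The chosen cut removes ten of the nineteen carbons and all four ester oxygens at once. Its precursor 2 cannot enolise and holds the ring pattern ready-made.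
- The esters arrive in place, so there is no triol, no protecting group and no primary-versus-tertiary acylation.
- The forward reaction asks that an O–CH2 carbon act as a nucleophile, survive next to its own ester, and choose acyl chloride and ketone carbonyls over ester carbonyls.

**C–Mg bond of 5, then C–I bond of 4.** Carbenoid 5 goes back to the iodomethyl ester 4 by halogen–metal exchange. Exchange is preferred over metal insertion or deprotonation because it runs at −78 °C, the only temperature range in which 5 can be expected to live. The C–I bond of 4 is activated by the geminal oxygen. Iodide 4 goes back to the commercial chloromethyl ester 3 by halide exchange. The polarity reversal of C9/C10 therefore costs one simple step, and the ester is never made or moved on the assembled skeleton.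

**Acyl C–Cl bond of 2.** Chloride 2 goes back to the commercial acid 1, which already holds C1–C8 and the OMe group. The chloride is chosen over an ester or amide of 1 for two reasons. The leaving group must depart at −78 °C, and the acyl carbon must outrank the isobutyrate carbonyls of 5, 6 and 7; a donor-substituted benzoate ester would rank below them.

## Roads not taken

Alternative 1: cut C4–C8, the route most chemists would draw first. The aryl bromide A1 is metalated and added to the acetonide-protected C3 ketone A2 to give the carbinol A3. Acid hydrolysis gives the triol A4, which is acylated twice at the primary hydroxyls. This is four steps in line against two. The dissonant pattern is bought in protected form and paid for with an acidic deprotection, the very condition under which C8–OH of A3 and A4 ionises, and with a final acylation that must stop at the diester. The shortcut of adding the aryl-metal directly to 1,3-bis(isobutyryloxy)acetone A5 sets a hindered, basic ortho-substituted aryl nucleophile against a ketone that is enolisable on both sides and flanked by two esters. In the chosen plan the nucleophile is small and weakly basic, and the first electrophile cannot enolise.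

Alternative 2: cut C8–O and C9–O. The 2-arylallyl ester A6 is dihydroxylated to the diol monoester A7, whose primary hydroxyl is then acylated; epoxidation followed by carboxylate opening differs only in reagents. A6 itself needs two to three steps from A1 (C–C coupling, then esterification), so the sequence has at least four steps. The two identical arms are made by different chemistry in different steps, which ignores the symmetry. The oxidised intermediates of this electron-rich α-substituted styrene sit one ionisation away from a 1,2-shift to a carbonyl compound.

Alternative 3: cut C9–O and C10–O. The oxetanol A8, from metalated A1 and oxetan-3-one A9, would be opened by isobutyric anhydride A10, which delivers both acyl groups with full atom economy. The route is short, but its C–C bond is that of Alternative 1. Acid activation of the ring oxygen competes with ionisation of C8–OH to a donor-stabilised oxetanyl cation, followed by arene capture and oligomerisation, while SN2 attack must occur at neopentyl-type CH2 groups. Nucleophilic (onium carboxylate) catalysis would need temperatures at which A10 also acylates C8–OH. One selectivity problem is exchanged for two.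

Key step: step 3

## Route

Step 1
Reactants: 1 2-methoxy-4-methylbenzoic acid
Product: 2 2-methoxy-4-methylbenzoyl chloride
Conditions: (COCl)2 (1.3 equiv), DMF (cat.), CH2Cl2, 0 °C to rt; evaporation, toluene chase, used crude
Reagents that add atoms: oxalyl chloride, ClC(=O)C(=O)Cl
Why: Standard acid chloride formation through the Vilsmeier-type chloroiminium catalyst; all by-products are gases, so 2 should be obtained free of protic material after stripping. The aryl methyl ether and the ring methyl group are inert under these conditions.

Step 2
Reactants: 3 chloromethyl isobutyrate (chloromethyl 2-methylpropanoate)
Product: 4 iodomethyl isobutyrate (iodomethyl 2-methylpropanoate)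
Conditions: NaI (1.5 equiv), acetone, rt, dark; filtration, aq Na2S2O3 wash, drying, used fresh
Reagents that add atoms: sodium iodide, [Na+].[I-]
Why: Finkelstein reaction at an oxygen-activated CH2 group, driven by precipitation of the chloride salt; it is routine for acyloxymethyl halides. The ester is untouched by neutral iodide.

Step 3
Reactants: 4 iodomethyl isobutyrate (two molecules enter the product); 2 2-methoxy-4-methylbenzoyl chloride
Product: 8 2-hydroxy-2-(2-methoxy-4-methylphenyl)propane-1,3-diyl bis(2-methylpropanoate), via (isobutyryloxy)methylmagnesium chloride 5 (not isolated), via α-acyloxy ketone 6 (not isolated), via chloromagnesium alkoxide 7 (not isolated)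
Conditions: 4 (2.5 equiv), iPrMgCl (2.4 equiv), THF/N-butylpyrrolidinone, −78 °C, 20 min; then 2 (1.0 equiv) in THF added slowly, −78 °C; AcOH in THF at −78 °C, then pH 7 phosphate buffer
Reagents that add atoms: none
Why: Proposed new method: iodine–magnesium exchange on 4, driven by the geminal acyloxy oxygen and by a five-membered C–Mg···O=C chelate, should give the magnesium carbenoid 5, an O–CH2 carbon of reversed polarity that can be joined to the likewise electrophilic acyl carbon C8. The closest known reaction types are the same exchange on iodomethyl pivalate with trapping by aldehydes and the classical twofold Grignard addition to acyl chlorides that gives tertiary alcohols with two identical groups, whereas a twofold addition of an acyloxymethylmagnesium reagent to an aroyl chloride has not been shown. Addition–elimination at 2 expels chloride at once and gives ketone 6, whose carbonyl is activated by the α-acyloxy group and held by magnesium between the C3–OMe and the carbonyl oxygen, so the second equivalent of 5 should add to C8 faster than it removes a C9 proton, giving 7. No ring is closed. No stereocentre is formed, since C8 receives two identical arms. The step needs chemoselectivity in the order aroyl chloride > chelated α-acyloxy aryl ketone >> isobutyrate ester at −78 °C, which is secured by the chloride leaving group of 2, by the non-enolisable first electrophile, and by adding 2 to preformed excess 5 so that no free iPrMgCl meets 2. Alkoxide 7 is protonated with AcOH at −78 °C before a 1,2 O-to-O acyl shift or epoxide closure can start. Should an acyl shift occur, it is reversible and the primary ester/tertiary alcohol arrangement is the more stable one, so mild base equilibration should lead back to 8.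

## Compound list

1 | 2-methoxy-4-methylbenzoic acid | COc1cc(C)ccc1C(=O)O | starting material
2 | 2-methoxy-4-methylbenzoyl chloride | COc1cc(C)ccc1C(=O)Cl | intermediate
3 | chloromethyl isobutyrate | CC(C)C(=O)OCCl | starting material
4 | iodomethyl isobutyrate | CC(C)C(=O)OCI | intermediate
5 | (isobutyryloxy)methylmagnesium chloride | CC(C)C(=O)OC[Mg]Cl | intermediate
6 | 2-(2-methoxy-4-methylphenyl)-2-oxoethyl isobutyrate | COc1cc(C)ccc1C(=O)COC(=O)C(C)C | intermediate
7 | chloromagnesium 1,3-bis(isobutyryloxy)-2-(2-methoxy-4-methylphenyl)propan-2-olate | COc1cc(C)ccc1C(O[Mg]Cl)(COC(=O)C(C)C)COC(=O)C(C)C | intermediate
8 | 2-hydroxy-2-(2-methoxy-4-methylphenyl)propane-1,3-diyl bis(2-methylpropanoate), achiral (CNP0109979.0) | COc1cc(C)ccc1C(O)(COC(=O)C(C)C)COC(=O)C(C)C | target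

## Step count and risks

Total steps: 3. Longest linear sequence: 2 (1 → 2 → 8, or 3 → 4 → 8).

**Step 3 (key step, proposed new method).**
- Most likely failures:
  - decay of the carbenoid before it is consumed, by α-elimination, by self-acylation at the isobutyrate carbonyl (less hindered than a pivalate), or by coupling with unreacted iodide;
  - proton transfer from C9 of the ketone stage in place of the second addition, which halts the reaction halfway;
  - acyl shift in the alkoxide if the quench is late.
- Fallback (known chemistry), from 2 back to 8:
  - Chloromethyllithium is generated at −78 °C from chloroiodomethane and MeLi·LiBr in the presence of 2. It adds twice and gives, after an AcOH quench, 1,3-dichloro-2-(2-methoxy-4-methylphenyl)propan-2-ol F1.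
  - F1 is heated with cesium isobutyrate and some isobutyric acid as buffer in DMF. The C8 alkoxide relays the substitution: closure to 2-(chloromethyl)-2-(2-methoxy-4-methylphenyl)oxirane F2, carboxylate opening at the CH2 terminus to 3-chloro-2-hydroxy-2-(2-methoxy-4-methylphenyl)propyl isobutyrate F3, closure again to [2-(2-methoxy-4-methylphenyl)oxiran-2-yl]methyl isobutyrate F4, and a second opening to 8.
  - The C1 unit is nucleophile first and electrophile second, so no ester ever meets an organometallic. The two-directional C8–C9/C8–C10 logic is kept.

**Step 2.**
- Most likely failure: loss of the iodide by hydrolysis, by light-induced decomposition or by carboxylate displacement during isolation, and carry-over of iodine or moisture that would consume the Grignard reagent in step 3.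
- Fallback, from 3 back to 5:
  - The carbenoid is released from sulfur instead of iodine. Compound 3 and sodium thiophenolate give (phenylsulfanyl)methyl isobutyrate F5.
  - One equivalent of mCPBA at low temperature gives (phenylsulfinyl)methyl isobutyrate F6, a storable precursor.
  - Sulfoxide–magnesium exchange with iPrMgCl at −78 °C, the exchange used for α-chloroalkyl magnesium carbenoids, should release 5.

**Step 1.**
- Most likely failure: incomplete conversion or partial hydrolysis on handling. Acidic protons and anhydride-type species then enter step 3, destroy the carbenoid and upset its stoichiometry.
- Fallback, from 1 back to 6: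
  - One arm is installed with normal polarity and only the second by umpolung. Compound 1 with two equivalents of MeLi gives 1-(2-methoxy-4-methylphenyl)ethanone F7.
  - CuBr2 in EtOAc/CHCl3 at reflux gives 2-bromo-1-(2-methoxy-4-methylphenyl)ethanone F8.
  - Potassium isobutyrate in DMF gives isolated 6, which is then treated with a single equivalent of 5 under the conditions of step 3.

## Further compounds

F1 | step 3 | 1,3-dichloro-2-(2-methoxy-4-methylphenyl)propan-2-ol | COc1cc(C)ccc1C(O)(CCl)CCl
F2 | step 3 | 2-(chloromethyl)-2-(2-methoxy-4-methylphenyl)oxirane (racemic) | COc1cc(C)ccc1C1(CCl)CO1
F3 | step 3 | 3-chloro-2-hydroxy-2-(2-methoxy-4-methylphenyl)propyl isobutyrate (racemic) | COc1cc(C)ccc1C(O)(CCl)COC(=O)C(C)C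
F4 | step 3 | [2-(2-methoxy-4-methylphenyl)oxiran-2-yl]methyl isobutyrate (racemic) | COc1cc(C)ccc1C1(COC(=O)C(C)C)CO1
F5 | step 2 | (phenylsulfanyl)methyl isobutyrate | CC(C)C(=O)OCSc1ccccc1
F6 | step 2 | (phenylsulfinyl)methyl isobutyrate (racemic at sulfur) | CC(C)C(=O)OCS(=O)c1ccccc1
F7 | step 1 | 1-(2-methoxy-4-methylphenyl)ethanone | COc1cc(C)ccc1C(C)=O
F8 | step 1 | 2-bromo-1-(2-methoxy-4-methylphenyl)ethanone | COc1cc(C)ccc1C(=O)CBr
A1 | alternative 1 | 2-bromo-5-methylanisole | COc1cc(C)ccc1Br
A2 | alternative 1 | 2,2-dimethyl-1,3-dioxan-5-one | CC1(C)OCC(=O)CO1
A3 | alternative 1 | 5-(2-methoxy-4-methylphenyl)-2,2-dimethyl-1,3-dioxan-5-ol | COc1cc(C)ccc1C1(O)COC(C)(C)OC1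
A4 | alternative 1 | 2-(2-methoxy-4-methylphenyl)propane-1,2,3-triol | COc1cc(C)ccc1C(O)(CO)CO
A5 | alternative 1 | 1,3-bis(isobutyryloxy)acetone | CC(C)C(=O)OCC(=O)COC(=O)C(C)C
A6 | alternative 2 | 2-(2-methoxy-4-methylphenyl)allyl isobutyrate | COc1cc(C)ccc1C(=C)COC(=O)C(C)C
A7 | alternative 2 | 2,3-dihydroxy-2-(2-methoxy-4-methylphenyl)propyl isobutyrate (racemic) | COc1cc(C)ccc1C(O)(CO)COC(=O)C(C)C
A8 | alternative 3 | 3-(2-methoxy-4-methylphenyl)oxetan-3-ol | COc1cc(C)ccc1C1(O)COC1
A9 | alternative 3 | oxetan-3-one | O=C1COC1
A10 | alternative 3 | isobutyric anhydride | CC(C)C(=O)OC(=O)C(C)C
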